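The last Q readings of oak and maple stood in a ratio of 1.45, while their L charges stood in a ratio of 2.24 the other way.

the same everywhere: J 10 mM
- oak: E 9.5 mM; L 6.7 mM; run made earlier
- maple: E 9.5 mM; L 15 mM; run made earlier
- flask: E 9.50 mM; L 10.0 mM; time 6.0 min

| run | time / min | Q / % | Z / % |
|---|---|---|---|
| oak | 0.500 | 10 | 21 |
| oak | 1.00 | 20 | 21 |
| oak | 1.50 | 30 | 29 |
| oak | 2.00 | 38 | 39 |
| oak | 2.50 | 41 | 43 |
| oak | 3.00 | 45 | 48 |
| oak | 4.00 | 45 | 53 |
| maple | 0.200 | 3 | 9 |
| maple | 0.500 | 4 | 18 |
| maple | 1.00 | 20 | 27 |
| maple | 1.50 | 22 | 34 |
| maple | 2.00 | 28 | 42 |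
| maple | 3.00 | 28 | 54 |
| maple | 4.00 | 31 | 60 |

(each reading ± 2 percentage points)

- solid, in amounts per volume of the solution: J
- the analysis behind the earlier runs scatters by 2 percentage points, standard deviation
- at the start none of J is in solution
- Z means what is dissolved; the solid is not counted in it
- Z is what J becomes in solution

- how much Q there is at 6.0 min, in percent of the J charged
- concentration of Z in solution at 6.0 min, in percent of saturation

I drew the Q curve of the flask from three landmarks. The start came first: oak read 20% at 1.00 min and maple read 20% at 1.00 min, so I took that same slope for the flask, though single readings carry their scatter.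

The level came next. I read each level as a divided charge of E: some goes to Q, some to a side path that grows with L. So I defined the price of Q, the millimoles of E charged per millimole of Q at the level, and let it rise in a straight line with L:

oak, last reading: 2.11
maple, last reading: 3.06
flask, at its L: 2.49
level of the flask: 38.1%

The knee came last. The starting line meets that level at 1.91 min, earlier than the asked 6.0 min, so I expected the flask to sit on its level by then. For saturation I made no reckoning.

The forecast gave 40% (36% to 44%) and 78% of saturation (60% to 97%), on the grounds “That suggests an equilibrium”. My level of 38.1% for the flask stood lower than the forecast's 40%, and I read the stall as a divided charge of E, not as an equilibrium.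

The flask gave 38.3% of Q, with Z at 99.0% of saturation.

    Z + E → Q (k = 4.45 M⁻¹ s⁻¹)
    2 E → D (k = 0.322 M⁻¹ s⁻¹)
    E + L → X (k = 1.22 M⁻¹ s⁻¹)
    J ⇌ Z, rate k4*(cs4 - [Z]) while solid is left; crystals form when [Z] > cs4 (solubility = 6.20 mM, k = 0.0167 s⁻¹)

In the flask E, the limiting reagent, stood at 0% of its charge at 6.00 min, and Q was still 38.3% of the J charged at 60.0 min. The price paid in the flask was 2.48. Applied to a neighbouring flask charged with 3.8 mM of E, all else held, my price of 2.49 gave 15.3% of Q, and that flask gave 16.6%.

The runs stem from a simulated flask from invented constants; scatter was added.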